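(Readings and results come from a simulation from invented constants, and the scatter is random.)

The meeting had 3 questions on one flask, all about the selectivity cTgt/(cTgt + cOfp), at an early, a middle and a late time.

| setting | beta | epsilon | flask |
|---|---|---|---|
| Sub | 0.20 M | 0.45 M | 0.30 M |
| Rea | 0.315 M | 0.315 M | 0.315 M |
| Cat | 1.5 mM | 1.5 mM | 1.5 mM |
| remark | run made earlier | run made earlier |  |
| time |  |  | 12 h |

| run | time / h | Tgt / % | Ofp / % |
|---|---|---|---|
| beta | 1.00 | 23.2 | 5.7 |
| beta | 2.00 | 44.7 | 11.7 |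
| beta | 3.00 | 57.2 | 16.3 |
| beta | 4.00 | 64.3 | 18.1 |
| beta | 5.00 | 69.3 | 19.2 |
| beta | 6.00 | 71.8 | 19.8 |
| beta | 8.00 | 75.4 | 21.1 |
| epsilon | 0.417 | 5.9 | 1.4 |
| epsilon | 1.00 | 18.9 | 4.3 |
| epsilon | 2.00 | 34.5 | 9.1 |
| epsilon | 3.00 | 42.5 | 11.5 |
| epsilon | 4.00 | 47.3 | 13.3 |
| epsilon | 6.00 | 51.3 | 14.5 |
| epsilon | 8.00 | 53.6 | 15.3 |

(each reading ± 0.3 percentage points)

- the earlier runs were read with a standard deviation of 0.3 percentage points

- share of Tgt in Tgt plus Ofp at 10 min
- share of Tgt in Tgt plus Ofp at 80 min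
- share of Tgt in Tgt plus Ofp at 12 h

I opened with the late readings. At 8.00 h the beta run reads a share of 78.1% and the epsilon run 77.8%, although their Sub charges differ. I proposed to read this plateau s as thermodynamic control, with Tgt and Ofp interconverting, and to treat Ofp as a first-order lag behind a steady feed of Tgt. The share at time t is then s + (1 − s)(τ/t)(1 − exp(−t/τ)).

At 1.00 h the beta run reads 80.3%, which gives 0.0980 h for τ, the lag time with which Ofp trails Tgt. The epsilon run reads 81.5% and gives 0.165 h, so τ is a rough reading.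

For the flask I therefore reckoned 88.6% to 91.8% at 10 min. With the beta lag I reckoned 79.7% at 80 min and 78.3% at 12 h, a time far longer than τ.

The forecaster gave 81.5% (78.5% to 85%), 80% (78.8% to 81.2%) and 78% (77.2% to 78.7%), holding that “early product forms at roughly 81–82% selectivity”. My early figure stands higher than the forecast's, and the disagreement was minuted.

The flask gives 91.3%, 79.9% and 78.1%, so the forecast is 9.8 points low at 10 min and within its ranges at the other times.

    Cat + Int ⇌ Int2 (K = 1.10 M⁻¹, k = 180 M⁻¹ min⁻¹)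
    Rea + Int2 → Cat + Tgt (k = 32.0 M⁻¹ min⁻¹)
    Tgt ⇌ Ofp (K = 0.280, k = 0.0360 min⁻¹)
    Sub + Cat → Cat + Int (k = 17.0 M⁻¹ min⁻¹)

By its own step, both ways together, the pair Tgt and Ofp relaxes with a half-life of 0.0702 h, short against 12 h. Used again at 0.360 h, the lag 0.0980 h gives 83.9%, and the flask then holds 5.28% Tgt and 0.841% Ofp, a share of 86.3%.

For a neighbouring flask, the same flask with 1.2 M of Sub, the lag gives 88.6% at 10 min and 78.3% at 12 h. Computed, that neighbouring flask has 91.1% and 78.1%, with 73.7% of the Sub charged still standing as Int at 12.0 h.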